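**Plan**

1. Retrosynthesis: the two aryl–CH bonds at the bridging methine are cut first (last the bond to C6 of the 2‑methylbutanoyl chroman, before it the bond to C6 of the 2‑methylpropanoyl chroman). Each chroman is then cut at C4–C4a and C2–C3, leaving an aryl–O–C(CH3)2 fragment and a two‑carbon unit.
2. Forward: phloroglucinol is C‑acylated, benzylated on two oxygens and etherified on the remaining ortho oxygen with a C(CH3)2–CO2R group. A decarboxylative radical (4+2) annulation with phenyl vinyl sulfone then closes each pyran ring, and the benzyl and sulfonyl helpers leave together. The 2‑methylpropanoyl chroman is condensed with 6‑methylheptanal and a sulfinic acid, and the second chroman is added last.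
3. Enabling feature: the pyran oxygen O1 with its quaternary C2(CH3)2 carries an oxygen‑stabilised tertiary radical once CO2 is lost. The single unsubstituted carbon ortho to that oxygen on the electron‑rich phloroglucinol ring (future C4a) accepts the electrophilic sulfonyl‑bearing radical at C4.
4. Stereochemistry: the (R) acyl centre is bought with (R)‑2‑methylbutanoic acid. The (R) bridging methine is set in the last step by a cinchona squaramide catalyst in a conjugate addition to an ortho‑quinone methide.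

Key step: step 5

Remark: CIP analysis of the target gives (R) at C2 of the 2‑methylbutanoyl group and (R) at the bridging methine (the chroman carrying the 2‑methylbutanoyl group ranks above the one carrying the 2‑methylpropanoyl group). Chroman numbering (O1, C2, C3, C4, C4a, C5–C8, C8a) is used throughout. The catalyst pseudoenantiomer that gives the (R) bridge in step 14 is chosen by trial. (R)‑2‑Methylbutanoic acid, 6‑methylheptanal and p‑toluenesulfinic acid are taken as purchasable.

**Route**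

Step 1
Reactants: 1 benzene‑1,3,5‑triol (phloroglucinol); 2 2‑methylpropanoyl chloride
Product: 3 2‑methyl‑1‑(2,4,6‑trihydroxyphenyl)propan‑1‑one
Conditions: AlCl3 (4 equiv), PhNO2/CH2Cl2, 0 °C to rt; ice/aq. HCl
Reagents that add atoms: none
Why: Friedel–Crafts acylation of the threefold activated ring should stop at the monoketone because the first acyl group deactivates the ring.

Step 2
Reactants: 3
Product: 4 1‑[2,4‑bis(benzyloxy)‑6‑hydroxyphenyl]‑2‑methylpropan‑1‑one
Conditions: BnBr (2.1 equiv), K2CO3 (2.2 equiv), DMF, 0 °C to rt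
Reagents that add atoms: benzyl bromide, BrCc1ccccc1
Why: Williamson etherification should take the para and one ortho hydroxyl and spare the last ortho hydroxyl, which is hydrogen‑bonded to the ketone.

Step 3
Reactants: 4; 5 tert‑butyl 2‑bromo‑2‑methylpropanoate
Product: 6 tert‑butyl 2‑[3,5‑bis(benzyloxy)‑2‑(2‑methylpropanoyl)phenoxy]‑2‑methylpropanoate
Conditions: Cs2CO3 (3 equiv), DMF, 60 °C
Reagents that add atoms: none
Why: Williamson‑type O‑alkylation of the cesium phenoxide with the tertiary alpha‑bromo ester (the standard entry to 2‑aryloxy‑2‑methylpropanoates) places the O–C(CH3)2 unit on the only oxygen that has an unsubstituted ortho carbon next to it.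

Step 4
Reactants: 6
Product: 8 1,3‑dioxoisoindolin‑2‑yl 2‑[3,5‑bis(benzyloxy)‑2‑(2‑methylpropanoyl)phenoxy]‑2‑methylpropanoate, via carboxylic acid 7 (not isolated)
Conditions: TFA/CH2Cl2 (1:4), anisole, 0 °C to rt; evaporate; then N‑hydroxyphthalimide, DIC, DMAP (cat.), CH2Cl2, rt
Reagents that add atoms: N‑hydroxyphthalimide, O=C1c2ccccc2C(=O)N1O
Why: acidolysis of the tert‑butyl ester should leave the aryl benzyl ethers intact, and the carbodiimide coupling (Steglich‑type esterification) gives the redox‑active ester that the decarboxylation needs.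

Step 5
Reactants: 8; 9 (ethenylsulfonyl)benzene (phenyl vinyl sulfone)
Product: 10 1‑[5,7‑bis(benzyloxy)‑2,2‑dimethyl‑4‑(phenylsulfonyl)‑3,4‑dihydro‑2H‑chromen‑8‑yl]‑2‑methylpropan‑1‑one (racemic at C4)
Conditions: fac‑Ir(ppy)3 (ppy = 2‑phenylpyridinato, 1 mol %), 9 (3 equiv), degassed MeCN (0.05 M), 450 nm LEDs, rt
Reagents that add atoms: none
Why: Electron transfer from the photoexcited trivalent iridium complex to the N‑acyloxyphthalimide releases phthalimide anion and CO2 and leaves the tertiary radical at the carbon on the aryl oxygen, which adds to the CH2 end of the vinyl sulfone (Giese addition, C2–C3 bond); the sulfonyl‑stabilised radical then attacks the free ortho carbon (C4–C4a bond), and the cyclohexadienyl radical is oxidised by the tetravalent iridium formed at the start and deprotonated by phthalimide anion, so that no external oxidant or reductant is needed. The closest known reaction type is the photoredox decarboxylative radical (4+2) annulation of N‑acyloxyphthalimides of aryloxyacetic acids with electron‑poor alkenes, which gives chromans. The pyran ring closes in the 6‑endo mode by homolytic aromatic substitution at the ortho carbon through a six‑membered transition state, which is preferred to five‑membered (5‑exo) ipso attack at the oxygen‑bearing carbon. The one new stereocentre, C4, forms without control and disappears with the sulfonyl group in step 6. The step needs chemoselectivity (addition to the alkene before the first radical is oxidised, ring closure before a second alkene adds or the radical is reduced) and regioselectivity: the first is secured by polarity matching (nucleophilic alkoxyalkyl radical with the electron‑poor alkene, electrophilic sulfonylalkyl radical with the trioxygenated ring), by the gem‑dimethyl group and by the absence of any stoichiometric reductant, the second by the ketone that blocks the other ortho carbon.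

Step 6
Reactants: 10
Product: 13 1‑(5,7‑dihydroxy‑2,2‑dimethyl‑3,4‑dihydro‑2H‑chromen‑8‑yl)‑2‑methylpropan‑1‑one, via diol sulfone 11 (not isolated), via quinone methide 12 (not isolated)
Conditions: H2 (1 atm), Pd/C (10 wt %), THF/MeOH, rt; filter; then NaBH4 (4 equiv), 0 °C to rt; aq. NH4Cl
Reagents that add atoms: none
Why: hydrogenolysis frees both phenols, the 5‑phenoxide then expels benzenesulfinate from C4 and borohydride reduces the resulting ortho‑quinone methide at C4 (reductive desulfonylation by elimination and 1,4‑hydride addition), while the hindered ketone is protected as its ortho‑phenoxide.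

Step 7
Reactants: 1 benzene‑1,3,5‑triol; 14 (2R)‑2‑methylbutanoic acid
Product: 16 (2R)‑2‑methyl‑1‑(2,4,6‑trihydroxyphenyl)butan‑1‑one, via acid chloride 15 (not isolated)
Conditions: (COCl)2 (1.1 equiv), DMF (cat.), CH2Cl2, 0 °C to rt; then added to 1, AlCl3 (4 equiv), PhNO2/CH2Cl2, 0 °C to rt; ice/aq. HCl
Reagents that add atoms: oxalyl chloride, O=C(Cl)C(=O)Cl (chlorine of 15 only)
Why: Friedel–Crafts acylation as in step 1; the stereocentre comes from the acid and should survive because no base is present and the temperature stays at or below rt, so that neither ketene formation nor enolisation is expected.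

Step 8
Reactants: 16
Product: 17 (2R)‑1‑[2,4‑bis(benzyloxy)‑6‑hydroxyphenyl]‑2‑methylbutan‑1‑one
Conditions: BnBr (2.1 equiv), K2CO3 (2.2 equiv), DMF, 0 °C to rt
Reagents that add atoms: benzyl bromide, BrCc1ccccc1
Why: Williamson etherification with the same selectivity as in step 2; the ortho phenoxide deactivates the ketone toward enolisation, so the alpha centre should be retained.

Step 9
Reactants: 17; 5 tert‑butyl 2‑bromo‑2‑methylpropanoate
Product: 18 tert‑butyl 2‑{3,5‑bis(benzyloxy)‑2‑[(2R)‑2‑methylbutanoyl]phenoxy}‑2‑methylpropanoate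
Conditions: Cs2CO3 (3 equiv), DMF, 60 °C
Reagents that add atoms: none
Why: Williamson‑type O‑alkylation as in step 3; carbonate should be too weak a base to enolise the hindered, twisted ketone, so the alpha centre should be retained.

Step 10
Reactants: 18
Product: 20 1,3‑dioxoisoindolin‑2‑yl 2‑{3,5‑bis(benzyloxy)‑2‑[(2R)‑2‑methylbutanoyl]phenoxy}‑2‑methylpropanoate, via carboxylic acid 19 (not isolated)
Conditions: TFA/CH2Cl2 (1:4), anisole, 0 °C to rt; evaporate; then N‑hydroxyphthalimide, DIC, DMAP (cat.), CH2Cl2, rt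
Reagents that add atoms: N‑hydroxyphthalimide, O=C1c2ccccc2C(=O)N1O
Why: tert‑butyl ester acidolysis and Steglich‑type esterification as in step 4, neither of which touches the alpha centre.

Step 11
Reactants: 20; 9 (ethenylsulfonyl)benzene
Product: 21 (2R)‑1‑[5,7‑bis(benzyloxy)‑2,2‑dimethyl‑4‑(phenylsulfonyl)‑3,4‑dihydro‑2H‑chromen‑8‑yl]‑2‑methylbutan‑1‑one (both C4 epimers)
Conditions: fac‑Ir(ppy)3 (ppy = 2‑phenylpyridinato, 1 mol %), 9 (3 equiv), degassed MeCN (0.05 M), 450 nm LEDs, rt
Reagents that add atoms: none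
Why: the same photoredox decarboxylative radical (4+2) annulation (Giese addition, then homolytic aromatic substitution) as in step 5 under neutral conditions; C4 forms as both epimers, which converge in step 12.

Step 12
Reactants: 21
Product: 24 (2R)‑1‑(5,7‑dihydroxy‑2,2‑dimethyl‑3,4‑dihydro‑2H‑chromen‑8‑yl)‑2‑methylbutan‑1‑one, via diol sulfone 22 (not isolated), via quinone methide 23 (not isolated)
Conditions: H2 (1 atm), Pd/C (10 wt %), THF/MeOH, rt; filter; then NaBH4 (4 equiv), 0 °C to rt; aq. NH4Cl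
Reagents that add atoms: none
Why: hydrogenolysis and reductive desulfonylation through the ortho‑quinone methide as in step 6; C4 becomes CH2 and the acyl centre is shielded by the ortho‑phenoxide.

Step 13
Reactants: 13; 25 6‑methylheptanal
Product: 27 1‑{5,7‑dihydroxy‑2,2‑dimethyl‑6‑[6‑methyl‑1‑(4‑methylbenzenesulfonyl)heptyl]‑3,4‑dihydro‑2H‑chromen‑8‑yl}‑2‑methylpropan‑1‑one (racemic), via carbinol 26 (not isolated)
Conditions: 25 (1.5 equiv), p‑TolSO2H (2 equiv), TsOH·H2O (10 mol %), CH2Cl2, MgSO4, rt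
Reagents that add atoms: 4‑methylbenzenesulfinic acid, Cc1ccc(cc1)S(O)=O
Why: acid‑catalysed hydroxyalkylation at C6, the only unsubstituted ring carbon, gives carbinol 26, whose benzylic hydroxyl is then replaced at sulfur by the soft sulfinic acid in an acid‑promoted SN1‑type substitution through the benzylic cation stabilised by the two ortho hydroxyls (a sulfinate variant of the three‑component Betti/Mannich condensation), so that the reaction should stop at the sulfone; its stereocentre is racemic and is erased in step 14.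

Step 14
Reactants: 27; 24
Product: 29 (2R)‑1‑{6‑[(1R)‑1‑[5,7‑dihydroxy‑2,2‑dimethyl‑8‑(2‑methylpropanoyl)‑3,4‑dihydro‑2H‑chromen‑6‑yl]‑6‑methylheptyl]‑5,7‑dihydroxy‑2,2‑dimethyl‑3,4‑dihydro‑2H‑chromen‑8‑yl}‑2‑methylbutan‑1‑one, via quinone methide 28 (not isolated)
Conditions: 24 (1.1 equiv), quinidine‑ or quinine‑derived 9‑epi squaramide 3‑{[3,5‑bis(trifluoromethyl)phenyl]amino}‑4‑[(6'‑methoxycinchonan‑9‑yl)amino]cyclobut‑3‑ene‑1,2‑dione (10 mol %, the pseudoenantiomer that delivers 29), sat. aq. NaHCO3/CHCl3, 0 °C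
Reagents that add atoms: none
Why: bicarbonate releases sulfinate from 27 to give the neutral ortho‑quinone methide 28, which is generated only here, and the bifunctional catalyst (squaramide N–H groups on the quinone methide carbonyl, quinuclidine on the acidic 5‑hydroxyl of 24) should deliver C6 of 24 to one face of the exocyclic C=C in an organocatalytic asymmetric Friedel–Crafts‑type conjugate addition that sets the (R) bridge, while no regioisomer or homodimer can form because C6 of 24 is its only free ring carbon and 28 has none.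

**Compound list**

1 | benzene‑1,3,5‑triol (phloroglucinol) | Oc1cc(O)cc(O)c1 | starting material
2 | 2‑methylpropanoyl chloride | CC(C)C(Cl)=O | starting material
3 | 2‑methyl‑1‑(2,4,6‑trihydroxyphenyl)propan‑1‑one | CC(C)C(=O)c1c(O)cc(O)cc1O | intermediate
4 | 1‑[2,4‑bis(benzyloxy)‑6‑hydroxyphenyl]‑2‑methylpropan‑1‑one | CC(C)C(=O)c1c(O)cc(OCc2ccccc2)cc1OCc1ccccc1 | intermediate
5 | tert‑butyl 2‑bromo‑2‑methylpropanoate | CC(C)(Br)C(=O)OC(C)(C)C | starting material
6 | tert‑butyl 2‑[3,5‑bis(benzyloxy)‑2‑(2‑methylpropanoyl)phenoxy]‑2‑methylpropanoate | CC(C)C(=O)c1c(OC(C)(C)C(=O)OC(C)(C)C)cc(OCc2ccccc2)cc1OCc1ccccc1 | intermediate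
7 | 2‑[3,5‑bis(benzyloxy)‑2‑(2‑methylpropanoyl)phenoxy]‑2‑methylpropanoic acid | CC(C)C(=O)c1c(OC(C)(C)C(O)=O)cc(OCc2ccccc2)cc1OCc1ccccc1 | intermediate (not isolated)
8 | 1,3‑dioxoisoindolin‑2‑yl 2‑[3,5‑bis(benzyloxy)‑2‑(2‑methylpropanoyl)phenoxy]‑2‑methylpropanoate | CC(C)C(=O)c1c(OC(C)(C)C(=O)ON2C(=O)c3ccccc3C2=O)cc(OCc2ccccc2)cc1OCc1ccccc1 | intermediate
9 | (ethenylsulfonyl)benzene (phenyl vinyl sulfone) | C=CS(=O)(=O)c1ccccc1 | starting material
10 | 1‑[5,7‑bis(benzyloxy)‑2,2‑dimethyl‑4‑(phenylsulfonyl)‑3,4‑dihydro‑2H‑chromen‑8‑yl]‑2‑methylpropan‑1‑one, racemic at C4 | CC(C)C(=O)c1c(OCc2ccccc2)cc(OCc2ccccc2)c2c1OC(C)(C)CC2S(=O)(=O)c1ccccc1 | intermediate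
11 | 1‑[5,7‑dihydroxy‑2,2‑dimethyl‑4‑(phenylsulfonyl)‑3,4‑dihydro‑2H‑chromen‑8‑yl]‑2‑methylpropan‑1‑one, racemic | CC(C)C(=O)c1c(O)cc(O)c2c1OC(C)(C)CC2S(=O)(=O)c1ccccc1 | intermediate (not isolated)
12 | 7‑hydroxy‑2,2‑dimethyl‑8‑(2‑methylpropanoyl)‑2,3‑dihydro‑5H‑chromen‑5‑one (ortho‑quinone methide) | CC(C)C(=O)C1=C2OC(C)(C)CC=C2C(=O)C=C1O | intermediate (not isolated)
13 | 1‑(5,7‑dihydroxy‑2,2‑dimethyl‑3,4‑dihydro‑2H‑chromen‑8‑yl)‑2‑methylpropan‑1‑one | CC(C)C(=O)c1c(O)cc(O)c2c1OC(C)(C)CC2 | intermediate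
14 | (2R)‑2‑methylbutanoic acid | CC[C@@H](C)C(O)=O | starting material
15 | (2R)‑2‑methylbutanoyl chloride | CC[C@@H](C)C(Cl)=O | intermediate (not isolated)
16 | (2R)‑2‑methyl‑1‑(2,4,6‑trihydroxyphenyl)butan‑1‑one | CC[C@@H](C)C(=O)c1c(O)cc(O)cc1O | intermediate
17 | (2R)‑1‑[2,4‑bis(benzyloxy)‑6‑hydroxyphenyl]‑2‑methylbutan‑1‑one | CC[C@@H](C)C(=O)c1c(O)cc(OCc2ccccc2)cc1OCc1ccccc1 | intermediate
18 | tert‑butyl 2‑{3,5‑bis(benzyloxy)‑2‑[(2R)‑2‑methylbutanoyl]phenoxy}‑2‑methylpropanoate | CC[C@@H](C)C(=O)c1c(OC(C)(C)C(=O)OC(C)(C)C)cc(OCc2ccccc2)cc1OCc1ccccc1 | intermediate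
19 | 2‑{3,5‑bis(benzyloxy)‑2‑[(2R)‑2‑methylbutanoyl]phenoxy}‑2‑methylpropanoic acid | CC[C@@H](C)C(=O)c1c(OC(C)(C)C(O)=O)cc(OCc2ccccc2)cc1OCc1ccccc1 | intermediate (not isolated)
20 | 1,3‑dioxoisoindolin‑2‑yl 2‑{3,5‑bis(benzyloxy)‑2‑[(2R)‑2‑methylbutanoyl]phenoxy}‑2‑methylpropanoate | CC[C@@H](C)C(=O)c1c(OC(C)(C)C(=O)ON2C(=O)c3ccccc3C2=O)cc(OCc2ccccc2)cc1OCc1ccccc1 | intermediate
21 | (2R)‑1‑[5,7‑bis(benzyloxy)‑2,2‑dimethyl‑4‑(phenylsulfonyl)‑3,4‑dihydro‑2H‑chromen‑8‑yl]‑2‑methylbutan‑1‑one, both C4 epimers | CC[C@@H](C)C(=O)c1c(OCc2ccccc2)cc(OCc2ccccc2)c2c1OC(C)(C)CC2S(=O)(=O)c1ccccc1 | intermediate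
22 | (2R)‑1‑[5,7‑dihydroxy‑2,2‑dimethyl‑4‑(phenylsulfonyl)‑3,4‑dihydro‑2H‑chromen‑8‑yl]‑2‑methylbutan‑1‑one, both C4 epimers | CC[C@@H](C)C(=O)c1c(O)cc(O)c2c1OC(C)(C)CC2S(=O)(=O)c1ccccc1 | intermediate (not isolated)
23 | 7‑hydroxy‑2,2‑dimethyl‑8‑[(2R)‑2‑methylbutanoyl]‑2,3‑dihydro‑5H‑chromen‑5‑one (ortho‑quinone methide) | CC[C@@H](C)C(=O)C1=C2OC(C)(C)CC=C2C(=O)C=C1O | intermediate (not isolated)
24 | (2R)‑1‑(5,7‑dihydroxy‑2,2‑dimethyl‑3,4‑dihydro‑2H‑chromen‑8‑yl)‑2‑methylbutan‑1‑one | CC[C@@H](C)C(=O)c1c(O)cc(O)c2c1OC(C)(C)CC2 | intermediate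
25 | 6‑methylheptanal | CC(C)CCCCC=O | starting material
26 | 1‑[5,7‑dihydroxy‑6‑(1‑hydroxy‑6‑methylheptyl)‑2,2‑dimethyl‑3,4‑dihydro‑2H‑chromen‑8‑yl]‑2‑methylpropan‑1‑one, racemic | CC(C)C(=O)c1c(O)c(C(O)CCCCC(C)C)c(O)c2c1OC(C)(C)CC2 | intermediate (not isolated)
27 | 1‑{5,7‑dihydroxy‑2,2‑dimethyl‑6‑[6‑methyl‑1‑(4‑methylbenzenesulfonyl)heptyl]‑3,4‑dihydro‑2H‑chromen‑8‑yl}‑2‑methylpropan‑1‑one, racemic | CC(C)C(=O)c1c(O)c(C(CCCCC(C)C)S(=O)(=O)c3ccc(C)cc3)c(O)c2c1OC(C)(C)CC2 | intermediate
28 | 7‑hydroxy‑2,2‑dimethyl‑6‑(6‑methylheptylidene)‑8‑(2‑methylpropanoyl)‑3,4‑dihydro‑2H‑chromen‑5(6H)‑one (ortho‑quinone methide) | CC(C)C(=O)C1=C(O)C(=CCCCCC(C)C)C(=O)C2=C1OC(C)(C)CC2 | intermediate (not isolated)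
29 | (2R)‑1‑{6‑[(1R)‑1‑[5,7‑dihydroxy‑2,2‑dimethyl‑8‑(2‑methylpropanoyl)‑3,4‑dihydro‑2H‑chromen‑6‑yl]‑6‑methylheptyl]‑5,7‑dihydroxy‑2,2‑dimethyl‑3,4‑dihydro‑2H‑chromen‑8‑yl}‑2‑methylbutan‑1‑one | CC[C@@H](C)C(=O)c1c(O)c([C@H](CCCCC(C)C)c2c(O)c3c(c(C(=O)C(C)C)c2O)OC(C)(C)CC3)c(O)c2c1OC(C)(C)CC2 | target

**Count and risks**

Total step count: 14. Longest linear sequence: 8 steps (steps 1 to 6, 13 and 14).

Steps most likely to fail:

Step 14. Facial selectivity may be poor, because the quinone methide can exist as two carbonyl tautomers and two alkene geometries, and because the phenoxide of 24 can add without the catalyst at the phase boundary. Even in the good case a final polish on a chiral phase may be needed, since the bridge epimer is a diastereomer with remote centres. Fallback: setting out from 27 and 24, the union is run with an achiral base (Et3N, CH2Cl2, rt) and is expected to give 29 together with its bridge epimer (2R)‑1‑{6‑[(1S)‑1‑[5,7‑dihydroxy‑2,2‑dimethyl‑8‑(2‑methylpropanoyl)‑3,4‑dihydro‑2H‑chromen‑6‑yl]‑6‑methylheptyl]‑5,7‑dihydroxy‑2,2‑dimethyl‑3,4‑dihydro‑2H‑chromen‑8‑yl}‑2‑methylbutan‑1‑one F1. Because the acyl centre is fixed the two are diastereomers, and they are separated by preparative HPLC on a cellulose tris(3,5‑dimethylphenylcarbamate) phase, which comes back to the route at 29.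

Step 5. The radical sequence may leave its course: oxidation of the first radical before it meets the alkene, telomerisation with more vinyl sulfone, reduction of the adduct radical before ring closure, or ipso attack at the oxygen‑bearing carbon. Fallback: setting out from 4, copper‑catalysed O‑alkylation with 3‑chloro‑3‑methylbut‑1‑yne (CuCl2 cat., DBU, MeCN, 0 °C) should give 1‑{2,4‑bis(benzyloxy)‑6‑[(2‑methylbut‑3‑yn‑2‑yl)oxy]phenyl}‑2‑methylpropan‑1‑one F2. Heating (N,N‑diethylaniline, 180 °C) should bring about aromatic Claisen rearrangement to the one free ortho carbon, 1,5‑hydrogen shift and oxa‑6π electrocyclisation to 1‑[5,7‑bis(benzyloxy)‑2,2‑dimethyl‑2H‑chromen‑8‑yl]‑2‑methylpropan‑1‑one F3. Hydrogenation (H2, Pd/C, THF/MeOH) then saturates C3=C4 and removes both benzyl groups, which comes back to the route at 13.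

Step 13. The benzylic cation formed from the carbinol may be captured by a second molecule of 13 faster than by the sulfinic acid, which would give the symmetric bis‑chromanyl alkane, or the sulfone may ionise again during isolation. Fallback: setting out from 13 and 25, a Betti condensation with morpholine (EtOH, rt) uses a preformed iminium ion as electrophile, so that neither a benzylic cation nor a quinone methide is present while free 13 remains, and should give 1‑{5,7‑dihydroxy‑2,2‑dimethyl‑6‑[6‑methyl‑1‑(morpholin‑4‑yl)heptyl]‑3,4‑dihydro‑2H‑chromen‑8‑yl}‑2‑methylpropan‑1‑one F4. Treatment of F4 with p‑toluenesulfinic acid (2 equiv, CH2Cl2, rt) exchanges morpholine for sulfinate and comes back to the route at 27.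

**Further compounds**

F1 | step 14 | (2R)‑1‑{6‑[(1S)‑1‑[5,7‑dihydroxy‑2,2‑dimethyl‑8‑(2‑methylpropanoyl)‑3,4‑dihydro‑2H‑chromen‑6‑yl]‑6‑methylheptyl]‑5,7‑dihydroxy‑2,2‑dimethyl‑3,4‑dihydro‑2H‑chromen‑8‑yl}‑2‑methylbutan‑1‑one | CC[C@@H](C)C(=O)c1c(O)c([C@@H](CCCCC(C)C)c2c(O)c3c(c(C(=O)C(C)C)c2O)OC(C)(C)CC3)c(O)c2c1OC(C)(C)CC2
F2 | step 5 | 1‑{2,4‑bis(benzyloxy)‑6‑[(2‑methylbut‑3‑yn‑2‑yl)oxy]phenyl}‑2‑methylpropan‑1‑one | CC(C)C(=O)c1c(OC(C)(C)C#C)cc(OCc2ccccc2)cc1OCc1ccccc1
F3 | step 5 | 1‑[5,7‑bis(benzyloxy)‑2,2‑dimethyl‑2H‑chromen‑8‑yl]‑2‑methylpropan‑1‑one | CC(C)C(=O)c1c(OCc2ccccc2)cc(OCc2ccccc2)c2c1OC(C)(C)C=C2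
F4 | step 13 | 1‑{5,7‑dihydroxy‑2,2‑dimethyl‑6‑[6‑methyl‑1‑(morpholin‑4‑yl)heptyl]‑3,4‑dihydro‑2H‑chromen‑8‑yl}‑2‑methylpropan‑1‑one (racemic) | CC(C)C(=O)c1c(O)c(C(CCCCC(C)C)N3CCOCC3)c(O)c2c1OC(C)(C)CC2
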